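## Structural features

Kweichowenol B is a single carbocycle, a cyclohex-2-ene in which five of the six ring carbons are functionalised. C1 is a fully substituted carbinol carrying the exocyclic methylene C7 (a benzoate ester); C2=C3 is the ring alkene; C4 bears the second benzoate; C5 and C6 are free secondary carbinols. The four stereocentres C4, C5, C6 and C1 are contiguous and every neighbouring pair of oxygens is trans. The C1 and C5 hydroxyls therefore lie on one face and the C4 benzoate, the C6 hydroxyl and C7 on the other (1R,4S,5S,6S). Fragile points are the two benzoates, which can migrate to adjacent free hydroxyls under base (C4 to C5, C7 to C1 or C6), and the allylic C1–OH and C4–OBz, which invite ionisation and allylic transposition under acid. The molecule is also at the oxidation level of a hydrated arene, so dehydrative aromatisation is a constant threat. The real difficulty is the quaternary C1 carbinol in a defined relationship to three consecutive secondary C–O stereocentres, together with the need to acylate only O7 and O4 among five oxygens. The feature exploited is the 1,4-relationship of the oxygens on C1 and C4 across C2=C3: this is what a C1=C2–C3=C4 diene leaves behind after taking up O2 at its termini, and such a diene with C5 and C6 already oxygenated is an arene dihydrodiol.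

## Logic of the disconnections

14 to 13: the two O–H bonds at C5 and C6 are replaced by O–Si bonds. Keeping the 5,6-diol masked until both benzoates are in place makes the acylations site-specific. The forward unmasking must be non-basic so that no benzoate migrates.

13 to 12 and 7: the acyl–O bond at C4 is cut. In 12 the C4 hydroxyl is the only secondary alcohol, so no selectivity problem arises beyond sparing the tertiary C1 carbinol.

12 to 11: the C4–H bond is cut, returning the carbinol to a ketone. The peroxide bridge of 9 necessarily places the C4 oxygen cis to the C1 oxygen, whereas 14 needs it trans. Passing through the sp2 carbon keeps the oxygen and erases the configuration. The forward reduction must be 1,2-selective and deliver hydride so that the hydroxyl ends trans to the C5 oxygen.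

11 to 10: the O–Si bond at C5 is cut. Capping the α-ketol hydroxyl prevents enediol epimerisation, differentiates O5 from O4 and provides the steric bias for the reduction. The forward step must distinguish a secondary from a tertiary alcohol.

10 to 9: the C4 carbonyl and the C1 carbinol are reconnected through an O–O bond and H4 is restored. One peroxide replaces two functional groups. The forward base-induced opening is regiochemically unambiguous because C1 carries no hydrogen.

9 to 8: the C1–O and C4–O bonds are cut and O2 is removed. This deletes the bicycle, the quaternary stereocentre and the C4 stereocentre in one stroke and leaves a flat diene. The forward cycloaddition must occur on the face anti to the C6 silyl ether and syn to the free C5 hydroxyl, and must outrun the ene pathway. The free hydroxyl in 8 is kept deliberately as the directing group.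

8 to 6 and 7: the acyl–O bond at C7 is cut. The forward acylation must prefer the primary allylic hydroxyl over the secondary one at C5.

6 to 4 and 5: the C1–C7 bond is cut to an alkenyl bromide and a hydroxymethyl stannane. Bromine is the placeholder for C7 and comes with the starting material. The coupling must tolerate a free hydroxyl and a sensitive diene.

4 to 3 to 2 to 1: the C6 O–Si bond, the temporary C5 ester and finally the C5–O bond itself are cut. In 1 the C6 oxygen already has the configuration of 14 and C5 has the opposite one. C5 is therefore inverted by SN2 esterification of the hydroxyl remote from bromine, and the ester then masks O5 while O6 is silylated. An electron-poor aryl ester is chosen so that it can be removed under conditions too mild for silyl migration. The forward inversion must be regioselective and must not aromatise the dienediol.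

## Other disconnections considered

Alternative 1: The ring is traced to the achiral dienol A1, a dearomatised quinol ketal, and the C5–O and C6–O bonds are cut as an oxirane.
- Forward step: the C1 hydroxyl of A1 binds a chiral bis-hydroxamate complex of Hf(OtBu)4 or VO(OiPr)3, which transfers an oxygen of an alkyl hydroperoxide to one enantiotopic alkene, giving the syn-epoxide A2.
- In its favour: A1 should be reachable in two or three steps from a simple phenol, and absolute configuration comes from a catalyst, so either enantiomer is accessible. On starting-material cost and probably on step count this plan is the equal or the better of the chosen one.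
- Against it: A2 must be opened trans at C6, the carbon next to the quaternary centre, not at C5, or the wrong diastereomer results. Participation by the C7 benzoate could steer this but risks scrambling the ester.
- Comparison: the C4 ketone unveiled from the ketal still has to be reduced trans to O5, so that issue is the same in both plans. Mechanistically, a metal-bound peroxide transfer in a chiral pocket must earn its enantioselectivity on this substrate, whereas the chosen plan inherits enantiopurity from 1.

Alternative 2: The C4–C5 and C1–C6 bonds are cut, leading to the hydroxypyrone A3 and the enedione A4.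
- Forward step: a chiral amine base activates A3 for a [4+2] cycloaddition with A4, giving the bridged lactone A5.
- In its favour: the carbocycle and all four stereocentres, including quaternary C1, arise in one step from two achiral compounds. The lactone bridge ties C7 and O4 to the same face, which is exactly the trans C1–OH/C4–O relationship of 14. No corrective redox at C4 is needed, so on this point the alternative is better than the chosen plan.
- Against it: C5 and C6 arrive as acetyl groups and need two Baeyer–Villiger oxidations beside a strained alkene. The catalyst must also select the orientation of the trans dienophile that puts the C5 acetyl syn to the alkene.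
- Comparison: after the lactone is opened, five oxygens must be told apart with acetates and benzoates side by side. Ring construction is shorter than in the chosen plan, but the endgame would probably be longer and less selective, so overall step economy is at best equal.

Alternative 3: The C1–C6 bond is cut, giving the open-chain (Z)-keto aldehyde A6.
- Forward step: a chiral triazolium-derived carbene converts the C6 aldehyde of A6 into an acyl-anion equivalent that adds to the C1 ketone, closing the ring as the α-ketol A7.
- In its favour: both benzoates and the C5 silyl ether are installed on the chain before cyclisation, so no selective acylation on the ring is needed. The endgame from A7 (hydroxyl-directed C6 reduction, desilylation) is shorter. On both points it is better than the chosen plan.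
- Against it: A6 is delicate. The α-silyloxy aldehyde can epimerise at C5, the (Z)-enone can isomerise, and the carbene–aldehyde adduct has an α-oxygen leaving group that opens a redox-elimination pathway.
- Comparison: C1 is set by catalyst control that may be mismatched with C4 and C5, whereas the cycloaddition of the chosen plan is substrate-controlled by two cooperating groups. Building A6 stereoselectively would take more steps than the five needed to reach 8, so the overall sequence should be longer.

Key step: step 6

Remark: atoms are numbered as in the target throughout. On this numbering the benzoyloxymethyl group of diene 8 sits on the diene terminus C1 (a 1-substituted, not 2-substituted, cyclohexa-1,3-diene). With that locant corrected, 1, 8 and 9 are stereochemically consistent with 14 (C6 retained from 1, C5 inverted).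

## Route

Step 1
Reactants: 1 (1S,2S)-3-bromocyclohexa-3,5-diene-1,2-diol
Product: 2 (1R,6S)-5-bromo-6-hydroxycyclohexa-2,4-dien-1-yl 4-nitrobenzoate
Conditions: 4-O2NC6H4CO2H (1.1 equiv), PPh3, DIAD, THF, −20 to 0 °C
Reagents that add atoms: 4-nitrobenzoic acid, O=C(O)c1ccc(cc1)[N+](=O)[O-]
Why: Mitsunobu esterification; the hydroxyl remote from bromine is less hindered and more nucleophilic, so it should be activated as the oxyphosphonium ion and displaced by the carboxylate with SN2 inversion, setting C5 trans to the untouched C6 oxygen, while the acidic pronucleophile and low temperature should suppress elimination to a phenol.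

Step 2
Reactants: 2 (1R,6S)-5-bromo-6-hydroxycyclohexa-2,4-dien-1-yl 4-nitrobenzoate
Product: 3 (1R,6S)-5-bromo-6-[(tert-butyldimethylsilyl)oxy]cyclohexa-2,4-dien-1-yl 4-nitrobenzoate
Conditions: TBSOTf, 2,6-lutidine, CH2Cl2, −78 °C
Reagents that add atoms: tert-butyldimethylsilyl trifluoromethanesulfonate, CC(C)(C)[Si](C)(C)OS(=O)(=O)C(F)(F)F
Why: Silyl ether formation on the hindered hydroxyl next to the bromoalkene; the silyl triflate with a non-nucleophilic base at low temperature should be fast enough to forestall acyl migration, and no stereocentre is touched.

Step 3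
Reactants: 3 (1R,6S)-5-bromo-6-[(tert-butyldimethylsilyl)oxy]cyclohexa-2,4-dien-1-yl 4-nitrobenzoate
Product: 4 (1R,6S)-5-bromo-6-[(tert-butyldimethylsilyl)oxy]cyclohexa-2,4-dien-1-ol
Conditions: K2CO3 (0.3 equiv), MeOH, 0 °C
Reagents that add atoms: none
Why: Base-catalysed transesterification (methanolysis); the electron-poor ester should cleave at 0 °C, where a secondary silyl ether held trans-diaxial to the new alkoxide by allylic strain should neither cleave nor migrate.

Step 4
Reactants: 4 (1R,6S)-5-bromo-6-[(tert-butyldimethylsilyl)oxy]cyclohexa-2,4-dien-1-ol; 5 (tributylstannyl)methanol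
Product: 6 (1R,6R)-6-[(tert-butyldimethylsilyl)oxy]-5-(hydroxymethyl)cyclohexa-2,4-dien-1-ol
Conditions: Pd(PPh3)4 (5 mol %), toluene (degassed), 90 °C; aq. KF work-up
Reagents that add atoms: (tributylstannyl)methanol (5), CCCC[Sn](CCCC)(CCCC)CO
Why: Stille cross-coupling; zerovalent palladium inserts into the alkenyl C–Br bond, the α-oxygenated methylene should transfer from tin in preference to butyl, and reductive elimination forms C1–C7 at an sp2 carbon without touching a stereocentre (the descriptor at C6 changes only through priority).

Step 5
Reactants: 6 (1R,6R)-6-[(tert-butyldimethylsilyl)oxy]-5-(hydroxymethyl)cyclohexa-2,4-dien-1-ol; 7 benzoyl chloride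
Product: 8 [(5R,6R)-6-[(tert-butyldimethylsilyl)oxy]-5-hydroxycyclohexa-1,3-dien-1-yl]methyl benzoate
Conditions: BzCl (1.05 equiv), 2,4,6-collidine, CH2Cl2, −40 °C
Reagents that add atoms: benzoyl chloride (7), O=C(Cl)c1ccccc1
Why: Kinetically selective O-acylation; the primary allylic hydroxyl should react well before the secondary one flanked by the silyl ether when one equivalent of acyl chloride and a weak hindered base are used without a nucleophilic catalyst.

Step 6
Reactants: 8 [(5R,6R)-6-[(tert-butyldimethylsilyl)oxy]-5-hydroxycyclohexa-1,3-dien-1-yl]methyl benzoate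
Product: 9 [(1R,4R,7S,8R)-7-[(tert-butyldimethylsilyl)oxy]-8-hydroxy-2,3-dioxabicyclo[2.2.2]oct-5-en-1-yl]methyl benzoate
Conditions: O2, tetraphenylporphyrin (1 mol %), visible light, CH2Cl2, −30 °C
Reagents that add atoms: dioxygen (as singlet oxygen), O=O
Why: Energy transfer from the excited porphyrin converts ground-state O2 into singlet oxygen, which adds suprafacially across C1 and C4 of the s-cis-locked diene in a concerted [4+2] cycloaddition, forming C1–O and C4–O and leaving C2=C3. The closest known reaction type is the photooxygenation of cyclohexa-1,3-dienes derived from arene dihydrodiols to bicyclic endoperoxides. The one new ring, the six-membered 1,2-dioxene C1–O–O–C4–C3=C2, is closed by this cycloaddition and turns the carbocycle into a 2,3-dioxabicyclo[2.2.2]oct-5-ene. The new stereocentres C1 (R) and C4 (R) are set together by the face of the diene that oxygen attacks, and the bridge makes their oxygens necessarily cis. That face is fixed by the substrate: the C6 silyl ether, pushed pseudo-axial by allylic strain against the C1 substituent, shields its own face right beside C1, while the C5 hydroxyl on the opposite face can hydrogen-bond to the incoming oxygen in a non-coordinating solvent. The step therefore needs facial selectivity (anti to C6–OSi, syn to C5–OH), which both effects reinforce, and chemoselectivity for cycloaddition over the Schenck ene pathway, which the cisoid ring diene and the electron-poor oxygen-bearing allylic C–H bonds at C5, C6 and C7 should secure. Low temperature and an aprotic solvent should preserve both the hydrogen-bond steering and the peroxide.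

Step 7
Reactants: 9 [(1R,4R,7S,8R)-7-[(tert-butyldimethylsilyl)oxy]-8-hydroxy-2,3-dioxabicyclo[2.2.2]oct-5-en-1-yl]methyl benzoate
Product: 10 [(1R,5S,6S)-6-[(tert-butyldimethylsilyl)oxy]-1,5-dihydroxy-4-oxocyclohex-2-en-1-yl]methyl benzoate
Conditions: Et3N (0.5 equiv), CH2Cl2, 0 °C
Reagents that add atoms: none
Why: Kornblum–DeLaMare rearrangement; the amine can remove only H4, the sole hydrogen on a peroxide-bearing carbon, so O–O heterolysis should give the C4 enone and the C1 carbinol with C1 unchanged, and the mild base at 0 °C should leave the benzoate and the new α-ketol intact.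

Step 8
Reactants: 10 [(1R,5S,6S)-6-[(tert-butyldimethylsilyl)oxy]-1,5-dihydroxy-4-oxocyclohex-2-en-1-yl]methyl benzoate
Product: 11 [(1R,5S,6S)-5,6-bis[(tert-butyldimethylsilyl)oxy]-1-hydroxy-4-oxocyclohex-2-en-1-yl]methyl benzoate
Conditions: TBSOTf (1.1 equiv), 2,6-lutidine, CH2Cl2, −78 °C
Reagents that add atoms: tert-butyldimethylsilyl trifluoromethanesulfonate, CC(C)(C)[Si](C)(C)OS(=O)(=O)C(F)(F)F
Why: Silyl ether formation; with one equivalent of silyl triflate at −78 °C the secondary α-ketol hydroxyl should react and the tertiary C1 carbinol should not, which removes the epimerisable free ketol and installs the group that steers the reduction.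

Step 9
Reactants: 11 [(1R,5S,6S)-5,6-bis[(tert-butyldimethylsilyl)oxy]-1-hydroxy-4-oxocyclohex-2-en-1-yl]methyl benzoate
Product: 12 [(1R,4S,5R,6S)-5,6-bis[(tert-butyldimethylsilyl)oxy]-1,4-dihydroxycyclohex-2-en-1-yl]methyl benzoate
Conditions: NaBH4, CeCl3·7H2O, MeOH, −78 °C
Reagents that add atoms: none
Why: Luche reduction; the CeCl3-modified borohydride adds 1,2 to the enone, and axial hydride attack on the half-chair with the C5 silyloxy group pseudo-equatorial should place the new hydroxyl equatorial and trans to the C5 oxygen (4S), while esters and silyl ethers survive at −78 °C.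

Step 10
Reactants: 12 [(1R,4S,5R,6S)-5,6-bis[(tert-butyldimethylsilyl)oxy]-1,4-dihydroxycyclohex-2-en-1-yl]methyl benzoate; 7 benzoyl chloride
Product: 13 [(1R,4S,5R,6S)-4-(benzoyloxy)-5,6-bis[(tert-butyldimethylsilyl)oxy]-1-hydroxycyclohex-2-en-1-yl]methyl benzoate
Conditions: BzCl (1.5 equiv), pyridine, DMAP (0.1 equiv), CH2Cl2, 0 °C
Reagents that add atoms: benzoyl chloride (7), O=C(Cl)c1ccccc1
Why: Nucleophile-catalysed O-acylation; the C4 hydroxyl is the only secondary alcohol, the tertiary C1 carbinol should not acylate at 0 °C, and the C4–O bond is not broken, so the configuration is kept.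

Step 11
Reactants: 13 [(1R,4S,5R,6S)-4-(benzoyloxy)-5,6-bis[(tert-butyldimethylsilyl)oxy]-1-hydroxycyclohex-2-en-1-yl]methyl benzoate
Product: 14 [(1R,4S,5S,6S)-4-(benzoyloxy)-1,5,6-trihydroxycyclohex-2-en-1-yl]methyl benzoate (kweichowenol B)
Conditions: HF·pyridine, pyridine/THF, 0 °C to rt
Reagents that add atoms: none
Why: Fluoride-mediated desilylation under buffered, weakly acidic conditions; no alkoxide is generated, so the benzoates should not migrate, and the buffered medium should spare the allylic tertiary carbinol.

## Compound list

1 | (1S,2S)-3-bromocyclohexa-3,5-diene-1,2-diol | BrC1=CC=C[C@H](O)[C@@H]1O | starting material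
2 | (1R,6S)-5-bromo-6-hydroxycyclohexa-2,4-dien-1-yl 4-nitrobenzoate | BrC1=CC=C[C@@H](OC(=O)c2ccc(cc2)[N+](=O)[O-])[C@@H]1O | intermediate
3 | (1R,6S)-5-bromo-6-[(tert-butyldimethylsilyl)oxy]cyclohexa-2,4-dien-1-yl 4-nitrobenzoate | BrC1=CC=C[C@@H](OC(=O)c2ccc(cc2)[N+](=O)[O-])[C@@H]1O[Si](C)(C)C(C)(C)C | intermediate
4 | (1R,6S)-5-bromo-6-[(tert-butyldimethylsilyl)oxy]cyclohexa-2,4-dien-1-ol | BrC1=CC=C[C@@H](O)[C@@H]1O[Si](C)(C)C(C)(C)C | intermediate
5 | (tributylstannyl)methanol | CCCC[Sn](CCCC)(CCCC)CO | starting material
6 | (1R,6R)-6-[(tert-butyldimethylsilyl)oxy]-5-(hydroxymethyl)cyclohexa-2,4-dien-1-ol | OCC1=CC=C[C@@H](O)[C@@H]1O[Si](C)(C)C(C)(C)C | intermediate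
7 | benzoyl chloride | O=C(Cl)c1ccccc1 | starting material
8 | [(5R,6R)-6-[(tert-butyldimethylsilyl)oxy]-5-hydroxycyclohexa-1,3-dien-1-yl]methyl benzoate | O=C(OCC1=CC=C[C@@H](O)[C@@H]1O[Si](C)(C)C(C)(C)C)c1ccccc1 | intermediate
9 | [(1R,4R,7S,8R)-7-[(tert-butyldimethylsilyl)oxy]-8-hydroxy-2,3-dioxabicyclo[2.2.2]oct-5-en-1-yl]methyl benzoate | O=C(OC[C@]1(OO3)C=C[C@@H]3[C@@H](O)[C@@H]1O[Si](C)(C)C(C)(C)C)c1ccccc1 | intermediate
10 | [(1R,5S,6S)-6-[(tert-butyldimethylsilyl)oxy]-1,5-dihydroxy-4-oxocyclohex-2-en-1-yl]methyl benzoate | O=C(OC[C@]1(O)C=CC(=O)[C@@H](O)[C@@H]1O[Si](C)(C)C(C)(C)C)c1ccccc1 | intermediate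
11 | [(1R,5S,6S)-5,6-bis[(tert-butyldimethylsilyl)oxy]-1-hydroxy-4-oxocyclohex-2-en-1-yl]methyl benzoate | O=C(OC[C@]1(O)C=CC(=O)[C@@H](O[Si](C)(C)C(C)(C)C)[C@@H]1O[Si](C)(C)C(C)(C)C)c1ccccc1 | intermediate
12 | [(1R,4S,5R,6S)-5,6-bis[(tert-butyldimethylsilyl)oxy]-1,4-dihydroxycyclohex-2-en-1-yl]methyl benzoate | O=C(OC[C@]1(O)C=C[C@H](O)[C@@H](O[Si](C)(C)C(C)(C)C)[C@@H]1O[Si](C)(C)C(C)(C)C)c1ccccc1 | intermediate
13 | [(1R,4S,5R,6S)-4-(benzoyloxy)-5,6-bis[(tert-butyldimethylsilyl)oxy]-1-hydroxycyclohex-2-en-1-yl]methyl benzoate | O=C(OC[C@]1(O)C=C[C@H](OC(=O)c2ccccc2)[C@@H](O[Si](C)(C)C(C)(C)C)[C@@H]1O[Si](C)(C)C(C)(C)C)c1ccccc1 | intermediate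
14 | [(1R,4S,5S,6S)-4-(benzoyloxy)-1,5,6-trihydroxycyclohex-2-en-1-yl]methyl benzoate (kweichowenol B) | O=C(OC[C@]1(O)C=C[C@H](OC(=O)c2ccccc2)[C@@H](O)[C@@H]1O)c1ccccc1 | target

## Step count and least certain steps

Total step count: 11. Longest linear sequence: 11 steps (1 to 14); 5 and 7 are purchased.

Step 6 (key step). The most likely failures are insufficient facial discrimination, with oxygen also entering syn to the silyl ether if the hydrogen-bond steering is weak, and diversion into the ene manifold or decomposition of the peroxide. The fallback replaces the cycloaddition by an epoxide-based 1,4-oxygenation and sets out from 8.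
- Silylation of the C5 hydroxyl (TBSOTf, 2,6-lutidine, CH2Cl2, −78 °C) would give the bis-silyl diene F1.
- NaHCO3-buffered mCPBA in CH2Cl2 at 0 °C should epoxidise the more substituted C1=C2 bond anti to the adjacent C6 silyl ether, giving the vinyl epoxide F2 with the C1 oxygen already correct.
- PhSeNa (from (PhSe)2 and NaBH4 in EtOH) should open F2 at the allylic, non-quaternary C2 with inversion to the hydroxy selenide F3.
- Oxidation with H2O2/pyridine would give the allylic selenoxide. Its suprafacial [2,3]-sigmatropic shift delivers oxygen to C4 on the face that carried selenium, trans to the C1 hydroxyl. Cleavage of the selenenate rejoins the route at 12, bypassing steps 6 to 9.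

Step 1. The likely failures are incomplete regiocontrol between the two allylic hydroxyls and loss of material through elimination or aromatisation of the activated dienediol, including collapse of a cyclic dioxyphosphorane. The fallback differentiates the hydroxyls by protection before inversion and sets out from 1.
- TESCl/imidazole in DMF at −40 °C should silylate the less hindered distal hydroxyl to the mono-triethylsilyl ether F4.
- TBSOTf/2,6-lutidine would cap the proximal hydroxyl to give the mixed bis-silyl ether F5.
- PPTS in MeOH at 0 °C should remove only the triethylsilyl group, giving the cis-configured alcohol F6.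
- Mitsunobu esterification of F6, now the only free hydroxyl, with 4-nitrobenzoic acid would rejoin the route at 3.

Step 4. The likely failures are thermal [4+2] dimerisation or aromatisation of the diene at the coupling temperature, and sluggish transfer of the sp3 hydroxymethyl group with competing butyl transfer or protodebromination. The fallback introduces C7 as carbon monoxide and sets out from 4.
- Alkoxycarbonylation (Pd(OAc)2, PPh3, CO at 1 atm, Et3N, MeOH/DMF, 50 °C) would give the dienoate methyl ester F7.
- Reduction with iBu2AlH in CH2Cl2 at −78 °C would rejoin the route at 6.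

Step 9. The likely failure is hydride delivery to the other face of the C4 carbonyl if the two vicinal silyl ethers prefer a diaxial arrangement, which would give the alcohol cis to the C5 oxygen. The fallback sets C4 by SN2 inversion and sets out from 11.
- The same reduction, or a reagent-controlled Corey–Bakshi–Shibata reduction chosen for that face, would supply the C4-epimeric alcohol F8.
- Mitsunobu esterification of F8 with benzoic acid (PPh3, DIAD, toluene, 0 °C) would install the C4 benzoate with inversion and rejoin the route at 13, bypassing step 10.

## Further compounds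

F1 | step 6 | [(5R,6R)-5,6-bis[(tert-butyldimethylsilyl)oxy]cyclohexa-1,3-dien-1-yl]methyl benzoate (bis-silyl diene) | O=C(OCC1=CC=C[C@@H](O[Si](C)(C)C(C)(C)C)[C@@H]1O[Si](C)(C)C(C)(C)C)c1ccccc1
F2 | step 6 | C1–C2 epoxide of F1, oxirane oxygen anti to the C6 silyl ether (vinyl epoxide) | O=C(OC[C@]12O[C@H]1C=C[C@@H](O[Si](C)(C)C(C)(C)C)[C@@H]2O[Si](C)(C)C(C)(C)C)c1ccccc1
F3 | step 6 | C1 carbinol with C2 phenylselanyl group trans to the C1 hydroxyl, C3=C4 alkene, C5 and C6 silyl ethers (hydroxy selenide) | O=C(OC[C@]1(O)[C@H]([Se]c2ccccc2)C=C[C@@H](O[Si](C)(C)C(C)(C)C)[C@@H]1O[Si](C)(C)C(C)(C)C)c1ccccc1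
F4 | step 1 | 3-bromo cis-dihydrodiol with the hydroxyl remote from bromine as triethylsilyl ether | BrC1=CC=C[C@H](O[Si](CC)(CC)CC)[C@@H]1O
F5 | step 1 | 3-bromo cis-dihydrodiol, distal triethylsilyl ether and proximal tert-butyldimethylsilyl ether | BrC1=CC=C[C@H](O[Si](CC)(CC)CC)[C@@H]1O[Si](C)(C)C(C)(C)C
F6 | step 1 | cis-configured C5 epimer of 4 (distal hydroxyl free, proximal tert-butyldimethylsilyl ether) | BrC1=CC=C[C@H](O)[C@@H]1O[Si](C)(C)C(C)(C)C
F7 | step 4 | methyl (5R,6R)-6-[(tert-butyldimethylsilyl)oxy]-5-hydroxycyclohexa-1,3-diene-1-carboxylate | COC(=O)C1=CC=C[C@@H](O)[C@@H]1O[Si](C)(C)C(C)(C)C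
F8 | step 9 | C4 epimer of 12 (C4 hydroxyl cis to the C5 silyl ether and to the C1 hydroxyl) | O=C(OC[C@]1(O)C=C[C@@H](O)[C@@H](O[Si](C)(C)C(C)(C)C)[C@@H]1O[Si](C)(C)C(C)(C)C)c1ccccc1
A1 | alternative 1 | (1-hydroxy-4,4-dimethoxycyclohexa-2,5-dien-1-yl)methyl benzoate (achiral dienol) | O=C(OCC1(O)C=CC(OC)(OC)C=C1)c1ccccc1
A2 | alternative 1 | syn-5,6-epoxide of A1 (oxirane cis to the C1 hydroxyl, C4 dimethyl ketal, C2=C3 intact) | O=C(OC[C@]1(O)C=CC(OC)(OC)[C@H]2O[C@@H]12)c1ccccc1
A3 | alternative 2 | 3-hydroxy-2H-pyran-2-one | O=C1OC=CC=C1O
A4 | alternative 2 | (E)-hex-3-ene-2,5-dione | CC(=O)/C=C/C(C)=O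
A5 | alternative 2 | 7,8-diacetyl-4-hydroxy-2-oxabicyclo[2.2.2]oct-5-en-3-one (bridged lactone cycloadduct) | O=C3[C@]1(O)C=C[C@H](O3)[C@@H](C(C)=O)[C@@H]1C(C)=O
A6 | alternative 3 | (Z)-3,7-bis(benzoyloxy)-2-[(tert-butyldimethylsilyl)oxy]-6-oxohept-4-enal, its C2 and C3 configured as C5 and C4 of the target | O=C(OCC(=O)/C=C\[C@H](OC(=O)c1ccccc1)[C@@H](O[Si](C)(C)C(C)(C)C)C=O)c1ccccc1
A7 | alternative 3 | cyclic α-ketol (C6 ketone, C1 carbinol, C5 silyl ether, C7 and C4 benzoates) | O=C(OC[C@]1(O)C=C[C@H](OC(=O)c2ccccc2)[C@@H](O[Si](C)(C)C(C)(C)C)C1=O)c1ccccc1
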